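Slowness in this flask was a falling frequency, so I counted how many e-foldings the electrophile could get through in the time allowed.

electrophile 0.10 M; nucleophile 1.05 equiv; free base 3.00 equiv; protic impurity 0.0500 M; time 20 h

1. part of the electrophile that has reacted at 20 h
2. share of free nucleophile in free nucleophile and protonated nucleophile together, at 20 h

    electrophile + nucleophile ⇌ acid set free + target (K1 = 32, k1 = 1.7 L mol⁻¹ h⁻¹)
    nucleophile + acid set free ⇌ protonated nucleophile, settled at all times (K2 = 75000 L mol⁻¹)
    acid set free + free base ⇌ salt of the base, settled at all times (K3 = 14000 L mol⁻¹)
    electrophile + protic impurity → quenched substrate (k4 = 2.2 L mol⁻¹ h⁻¹)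
    nucleophile + target ⇌ idle adduct, settled at all times (K5 = 8.1 L mol⁻¹)

The electrophile was lost to the nucleophile and to the protic impurity. Each target set free one acid, which the nucleophile and the free base shared. At the start, with c(nucleophile) at 0.105 M, the loss frequency (a pseudo-first-order constant) was 0.289 h⁻¹.

Two things slowed it, and I carried one rule for the first: the split ratio, 5.36, which is protonated over free nucleophile divided by salt over free base.

I kept the starting division of the electrophile, which gave 0.0619 M of target, and I set the idle adduct aside. That left 0.0431 M of nucleophile, free or protonated. The acid was less than c(free base), 0.300 M, so I held c(free base) at its charge. I did not take the nucleophile's part as small, so I solved for it: the acid on the nucleophile and the acid on the base had to add up to the target, and the split ratio tied the two. The root of that quadratic was a ratio of protonated to free nucleophile of 0.770, so the free share came to 56.5%.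

Free nucleophile ended at 0.0244 M, down by a factor 4.30. Impurity ended at 0.0119 M, down by a factor 4.21. The end frequency was 0.0675 h⁻¹, lower than at the start. Hours pile up at the slow end, so I averaged the e-folding times, not the frequencies, and got 9.14 h. That gave 88.8%.

The forecast gave 89% and 59%, holding that “The nucleophile out-competes the base for acid by only about fivefold”.

The simulation gave 89.8% and 58.7%.

In this flask, the answer for the reacted part shifted by 5 points, the width of its margin, once the nucleophile charge moved to 0.807 equiv or 1.44 equiv. At the asked time this flask held 0.0349 M of salt and 0.265 M of free base, so the split ratio put the free share at 58.7%. The neighbour flask charged with 0.260 equiv of nucleophile held 0.0180 M of salt and 0.282 M of free base. There the split ratio put the free share at 74.5%, and that flask gave 74.5%.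

Its constants were set for the occasion; what happens was integrated by code.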